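**Plan**
- Retrosynthetic cuts, in order: the O5–Si and O7–Si bonds, then C2–C3 of ring C, then O1–C2, then the C8–prenyl bond. This leads back to 2,4,6-trihydroxyacetophenone, prenyl bromide and 4-methoxybenzaldehyde.
- Enabling feature: C2 carries both the ring A oxygen O1 and the 4-methoxyphenyl ring B, so it can ionise to a doubly stabilised O-aryl oxocarbenium carbon. C3 is the α-carbon of the C4 ketone and can be armed as an enol silane sitting ortho to O1 on ring A.
- Forward order: ring A is bought and prenylated at the future C8, and O5 and O7 are silylated. Ring B and C2 arrive together by O-alkylation of the remaining phenol, the acetyl group becomes its enol silane, and ring C closes last.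
- The group leaving C2 is a pivalate. An O-aryl O-alkyl acetal would ionise by expelling the phenol, whereas an O-aryl O-acyl acetal can only shed the carboxylate.
- Stereochemistry: C2 is the only stereocentre. It is created in the ring closure from a racemic acetal under control of a chiral imidodiphosphorimidate (IDPi) counter-anion, and it is preserved by a non-basic final desilylation.

Key step: step 6

Assumption: the sense of induction of the IDPi anion on this new substrate cannot be derived from analogy. The catalyst antipode (from (R)- or (S)-BINOL) that gives the (S)-flavanone is chosen after a test run.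

Step 1
Reactants: 1 2,4,6-trihydroxyacetophenone (slight excess); 2 prenyl bromide (1-bromo-3-methylbut-2-ene)
Product: 3 1-[2,4,6-trihydroxy-3-(3-methylbut-2-en-1-yl)phenyl]ethan-1-one
Conditions: KOH, H2O, 0 °C to rt; then aq HCl
Reagents that add atoms: none
Why: C-alkylation of the ambident phloroglucinol-type phenoxide in water, where solvation of oxygen steers the soft allylic bromide to carbon, is a known reaction of 1; the two free ring positions are equivalent, so only over-alkylation has to be limited by the excess of 1.

Step 2
Reactants: 3 1-[2,4,6-trihydroxy-3-(3-methylbut-2-en-1-yl)phenyl]ethan-1-one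
Product: 4 1-[4,6-bis(tert-butyldimethylsilyloxy)-2-hydroxy-3-(3-methylbut-2-en-1-yl)phenyl]ethan-1-one
Conditions: TBSCl (2.1 equiv), imidazole, DMF, 0 °C
Reagents that add atoms: tert-butyldimethylsilyl chloride, CC(C)(C)[Si](C)(C)Cl
Why: In this standard silyl ether formation the non-chelated 4-OH reacts first, and of the two hydroxyls able to chelate the acetyl oxygen the bulky chlorosilane should take the one next to the ring hydrogen (C6), leaving the OH wedged between acetyl and prenyl, the future O1, free and hydrogen-bonded.

Step 3
Reactants: 5 4-methoxybenzaldehyde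
Product: 6 chloro(4-methoxyphenyl)methyl 2,2-dimethylpropanoate (racemic)
Conditions: t-BuCOCl (0.95 equiv), ZnCl2 (2 mol %), CH2Cl2, −10 °C to rt; pentane, filtration under argon, used crude
Reagents that add atoms: pivaloyl chloride, CC(C)(C)C(=O)Cl
Why: ZnCl2-catalysed addition of an acyl chloride across an aldehyde C=O is the standard route to 1-chloroalkyl esters and is known for aromatic aldehydes; the new centre forms as a racemate, which is of no consequence, and the slight deficit of acid chloride leaves only inert aldehyde in crude 6.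

Step 4
Reactants: 4 1-[4,6-bis(tert-butyldimethylsilyloxy)-2-hydroxy-3-(3-methylbut-2-en-1-yl)phenyl]ethan-1-one; 6 chloro(4-methoxyphenyl)methyl 2,2-dimethylpropanoate
Product: 7 [2-acetyl-3,5-bis(tert-butyldimethylsilyloxy)-6-(3-methylbut-2-en-1-yl)phenoxy](4-methoxyphenyl)methyl 2,2-dimethylpropanoate (racemic)
Conditions: NaH (1.05 equiv), THF, 0 °C; then 6, −40 to 0 °C; Et3N-deactivated silica
Reagents that add atoms: none
Why: Williamson-type O-alkylation of a phenoxide by a 1-chloroalkyl carboxylate, the reaction used to make acyloxyalkyl ethers of phenols, should be fast here because the 4-methoxybenzylic chloride reacts in an SN1-like manner that tolerates the crowded oxygen, while the tert-butyl group blocks acyl transfer; the acetal carbon is racemic and is erased in step 6.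

Step 5
Reactants: 7 [2-acetyl-3,5-bis(tert-butyldimethylsilyloxy)-6-(3-methylbut-2-en-1-yl)phenoxy](4-methoxyphenyl)methyl 2,2-dimethylpropanoate
Product: 8 {3,5-bis(tert-butyldimethylsilyloxy)-6-(3-methylbut-2-en-1-yl)-2-[1-(trimethylsilyloxy)ethenyl]phenoxy}(4-methoxyphenyl)methyl 2,2-dimethylpropanoate (racemic)
Conditions: Me3SiCl (3 equiv), LiN(SiMe3)2 (1.3 equiv), THF, −78 °C (in situ quench); pentane/Et3N, cold aq NaHCO3, basic alumina plug
Reagents that add atoms: chlorotrimethylsilane, C[Si](C)(C)Cl
Why: Kinetic deprotonation of the methyl ketone with in situ silyl trapping gives the only possible enol silane and captures the enolate before it can attack the acetal carbon or the hindered, non-enolisable pivalate; amine/Me3SiOTf conditions are avoided because they would ionise the acetal and close the ring racemically.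

Step 6
Reactants: 8 {3,5-bis(tert-butyldimethylsilyloxy)-6-(3-methylbut-2-en-1-yl)-2-[1-(trimethylsilyloxy)ethenyl]phenoxy}(4-methoxyphenyl)methyl 2,2-dimethylpropanoate
Product: 10 (S)-5,7-bis(tert-butyldimethylsilyloxy)-4'-methoxy-8-prenylflavanone, via O-aryl oxocarbenium ion 9 (not isolated)
Conditions: IDPi acid (two 3,3'-diaryl-BINOL units, N-SO2CF3 groups; 2.5 mol %, antipode chosen for (S)-10), toluene (0.02 M), −78 °C; then Et3N
Reagents that add atoms: none
Why: Proposed new method: the acid is first silylated by a trace of 8, the silylium–IDPi pair then silylates the pivalate carbonyl oxygen (the most Lewis-basic site), Me3SiOPiv departs and cation 9, stabilised by O1 and ring B, stays paired with the chiral anion; C3 of the enol silane adds to C2 and the silyl group on the C4 oxygen passes to the next pivalate, which turns the cycle over. The closest known reaction type is the IDPi-catalysed Mukaiyama-type addition of enol silanes to oxocarbenium ions released from lactol acetates, and the racemic ring-forming relative is the Petasis–Ferrier rearrangement, but an intramolecular O-aryl version that builds a flavanone is not known. Ring C closes in a 6-(enolendo)-endo-trig mode, with both C2=O1 and C3=C4 inside the new ring. The only new stereocentre, C2, is set by the confined anion, which covers one face of the planar (E)-oxocarbenium carbon, and since both antipodes of 8 funnel into the same cation the whole racemate should converge on (S)-10. The step needs one-directional ionisation, which the acyloxy group secures because loss of the aryloxide would leave a much poorer acyloxy-substituted cation. It also needs chemoselectivity over a six-membered Prins attack by the C8 prenyl alkene, secured by the far higher nucleophilicity of the enol silane, and a suppressed racemic background, secured by −78 °C, the apolar solvent and rigorous removal of achiral acid from 8.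

Step 7
Reactants: 10 (S)-5,7-bis(tert-butyldimethylsilyloxy)-4'-methoxy-8-prenylflavanone
Product: 11 (2S)-5,7-dihydroxy-2-(4-methoxyphenyl)-8-(3-methylbut-2-en-1-yl)-2,3-dihydro-4H-chromen-4-one
Conditions: HF·pyridine, pyridine, THF, 0 °C; pH 7 phosphate buffer
Reagents that add atoms: none
Why: Fluoride cleavage of aryl silyl ethers in a buffered, mildly acidic medium generates no phenoxide or enolate, so retro-oxa-Michael opening to the chalcone (the racemisation path of C2) and acid cyclisation of the prenyl group onto O7 should both be avoided.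

**Compound list**
1 | 2,4,6-trihydroxyacetophenone | CC(=O)c1c(O)cc(O)cc1O | starting material
2 | prenyl bromide | CC(C)=CCBr | starting material
3 | 1-[2,4,6-trihydroxy-3-(3-methylbut-2-en-1-yl)phenyl]ethan-1-one | CC(=O)c1c(O)cc(O)c(CC=C(C)C)c1O | intermediate
4 | 1-[4,6-bis(tert-butyldimethylsilyloxy)-2-hydroxy-3-(3-methylbut-2-en-1-yl)phenyl]ethan-1-one | CC(=O)c1c(O[Si](C)(C)C(C)(C)C)cc(O[Si](C)(C)C(C)(C)C)c(CC=C(C)C)c1O | intermediate
5 | 4-methoxybenzaldehyde | COc1ccc(C=O)cc1 | starting material
6 | chloro(4-methoxyphenyl)methyl 2,2-dimethylpropanoate, racemic | COc1ccc(C(Cl)OC(=O)C(C)(C)C)cc1 | intermediate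
7 | [2-acetyl-3,5-bis(tert-butyldimethylsilyloxy)-6-(3-methylbut-2-en-1-yl)phenoxy](4-methoxyphenyl)methyl 2,2-dimethylpropanoate, racemic | CC(=O)c1c(O[Si](C)(C)C(C)(C)C)cc(O[Si](C)(C)C(C)(C)C)c(CC=C(C)C)c1OC(OC(=O)C(C)(C)C)c1ccc(OC)cc1 | intermediate
8 | {3,5-bis(tert-butyldimethylsilyloxy)-6-(3-methylbut-2-en-1-yl)-2-[1-(trimethylsilyloxy)ethenyl]phenoxy}(4-methoxyphenyl)methyl 2,2-dimethylpropanoate, racemic | C=C(O[Si](C)(C)C)c1c(O[Si](C)(C)C(C)(C)C)cc(O[Si](C)(C)C(C)(C)C)c(CC=C(C)C)c1OC(OC(=O)C(C)(C)C)c1ccc(OC)cc1 | intermediate
9 | O-aryl oxocarbenium ion (4-methoxybenzylidene oxonium of the ring A enol silane), paired with the IDPi anion | C=C(O[Si](C)(C)C)c1c(O[Si](C)(C)C(C)(C)C)cc(O[Si](C)(C)C(C)(C)C)c(CC=C(C)C)c1[O+]=Cc1ccc(OC)cc1 | intermediate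
10 | (S)-5,7-bis(tert-butyldimethylsilyloxy)-4'-methoxy-8-prenylflavanone | COc1ccc([C@@H]2CC(=O)c3c(O[Si](C)(C)C(C)(C)C)cc(O[Si](C)(C)C(C)(C)C)c(CC=C(C)C)c3O2)cc1 | intermediate
11 | (2S)-5,7-dihydroxy-2-(4-methoxyphenyl)-8-(3-methylbut-2-en-1-yl)-2,3-dihydro-4H-chromen-4-one | COc1ccc([C@@H]2CC(=O)c3c(O)cc(O)c(CC=C(C)C)c3O2)cc1 | target

**Step count**
Total steps: 7. Longest linear sequence: 6 (steps 1, 2, 4, 5, 6, 7). Step 3 is a one-step side branch.

**Steps most likely to fail**

**Step 6.**
- What may go wrong: poor facial selectivity, because the bulky bis-silylated cation may not seat in the confined pocket. Slow ionisation or a racemic background closure started by traces of achiral acid are also possible.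
- Fallback (known chemistry), from 4 and back to the route at 10. Heating 4 with N,N-dimethylformamide dimethyl acetal should give the enaminone (E)-1-[4,6-bis(tert-butyldimethylsilyloxy)-2-hydroxy-3-prenylphenyl]-3-(dimethylamino)prop-2-en-1-one F1.
- F1 closes with TsOH in CH2Cl2, losing dimethylamine, to 5,7-bis(tert-butyldimethylsilyloxy)-8-prenylchromone F2.
- A Hayashi–Miyaura-type asymmetric 1,4-addition of 4-methoxyphenylboronic acid then attaches ring B at C2 and delivers 10. Conditions would be [Rh(OH)(cod)]2 with an electron-poor chiral biaryl diphosphine of the antipode leading to S, in toluene/H2O at rt. In this variant the stereocentre comes from the C2–C1' bond formation.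

**Step 4.**
- What may go wrong: acyl transfer to the phenoxide, reversion of 6 to aldehyde and acid chloride, sluggish alkylation at the crowded chelated oxygen, or solvolysis during isolation.
- Fallback, from 4 and back to the route at 10. C2 is brought in at the ester oxidation level. Acylation with 4-methoxybenzoyl chloride (Et3N, DMAP) gives 2-acetyl-3,5-bis(tert-butyldimethylsilyloxy)-6-prenylphenyl 4-methoxybenzoate F3.
- Soft enolisation (Me3SiOTf, Et3N, CH2Cl2, 0 °C) is harmless at this stage and avoids a Baker–Venkataraman acyl shift. It gives 3,5-bis(tert-butyldimethylsilyloxy)-6-prenyl-2-[1-(trimethylsilyloxy)ethenyl]phenyl 4-methoxybenzoate F4.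
- Reductive acetylation of the ester (i-Bu2AlH, −78 °C; then pyridine, DMAP, Ac2O) gives {3,5-bis(tert-butyldimethylsilyloxy)-6-prenyl-2-[1-(trimethylsilyloxy)ethenyl]phenoxy}(4-methoxyphenyl)methyl acetate F5. F5 is cyclised under the conditions of step 6 to 10.

**Step 5.**
- What may go wrong: premature racemic ring closure by the lithium enolate, attack of the base at the ester, or protodesilylation during isolation.
- Fallback, from 4 and back to the route at 8. The order of events is inverted so that the acetal never meets a strong base. Double deprotonation of 4 (LiN(SiMe3)2, 2.1 equiv, THF, −78 °C) is followed by one equivalent of Me3SiCl.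
- This should silylate the more basic enolate oxygen and leave lithium 3,5-bis(tert-butyldimethylsilyloxy)-6-prenyl-2-[1-(trimethylsilyloxy)ethenyl]phenoxide F6.
- F6 is alkylated in the same flask with 6 to give 8.

Further compounds
F1 | step 6 | (E)-1-[4,6-bis(tert-butyldimethylsilyloxy)-2-hydroxy-3-prenylphenyl]-3-(dimethylamino)prop-2-en-1-one | CN(C)/C=C/C(=O)c1c(O)c(CC=C(C)C)c(O[Si](C)(C)C(C)(C)C)cc1O[Si](C)(C)C(C)(C)C
F2 | step 6 | 5,7-bis(tert-butyldimethylsilyloxy)-8-prenylchromone | O=c1ccoc2c(CC=C(C)C)c(O[Si](C)(C)C(C)(C)C)cc(O[Si](C)(C)C(C)(C)C)c12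
F3 | step 4 | 2-acetyl-3,5-bis(tert-butyldimethylsilyloxy)-6-prenylphenyl 4-methoxybenzoate | CC(=O)c1c(O[Si](C)(C)C(C)(C)C)cc(O[Si](C)(C)C(C)(C)C)c(CC=C(C)C)c1OC(=O)c1ccc(OC)cc1
F4 | step 4 | 3,5-bis(tert-butyldimethylsilyloxy)-6-prenyl-2-[1-(trimethylsilyloxy)ethenyl]phenyl 4-methoxybenzoate | C=C(O[Si](C)(C)C)c1c(O[Si](C)(C)C(C)(C)C)cc(O[Si](C)(C)C(C)(C)C)c(CC=C(C)C)c1OC(=O)c1ccc(OC)cc1
F5 | step 4 | {3,5-bis(tert-butyldimethylsilyloxy)-6-prenyl-2-[1-(trimethylsilyloxy)ethenyl]phenoxy}(4-methoxyphenyl)methyl acetate, racemic | C=C(O[Si](C)(C)C)c1c(O[Si](C)(C)C(C)(C)C)cc(O[Si](C)(C)C(C)(C)C)c(CC=C(C)C)c1OC(OC(C)=O)c1ccc(OC)cc1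
F6 | step 5 | lithium 3,5-bis(tert-butyldimethylsilyloxy)-6-prenyl-2-[1-(trimethylsilyloxy)ethenyl]phenoxide | [Li+].C=C(O[Si](C)(C)C)c1c(O[Si](C)(C)C(C)(C)C)cc(O[Si](C)(C)C(C)(C)C)c(CC=C(C)C)c1[O-]
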